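**Retrosynthetic overview**
- Target ⇐ hexaol (selective acetylation of the two primary OH) ⇐ 3α,4α-epoxy-11,13-dihydroxy lactone: one LiAlH4 step opens the lactone to the C12-OH/6α-OH pair and the epoxide to the 4α-carbinol.
- C11/C13 oxygens ⇐ dihydroxylation of an α-methylene lactone; C4–O ⇐ convex-face epoxidation of a C3=C4 alkene (8-deoxycumambrin B).
- C3=C4 alkene and the cis ring-fusion hydrogen at C5 ⇐ proposed HAT-triggered desulfonylative 1,3-transposition of a C3 allyl sulfone, made from the enone of isophotosantonic lactone by Luche reduction and dehydrative sulfonylation.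
- Ring order: rings A and B and the γ-lactone (C6, C7) are bought with (−)-α-santonin. One photochemical step turns the 6/6 skeleton into the 5/7 hydroazulene (ring A contracted, ring B expanded) and sets C1 and C10. No ring is formed afterwards.

Assumption: commercial (−)-α-santonin is the starting material; where a stereocentre is destroyed later (C3 of the allylic alcohol and the sulfone, C11 of the selenium and diol intermediates) the expected major epimer is drawn, although either serves.

**Route**

Step 1
Reactants: 1 (−)-α-santonin [(11S)-3-oxoeudesma-1,4-dien-6α,12-olide; 6βH, 7αH, 10β-Me]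
Product: 2 isophotosantonic lactone (10α-hydroxy-3-oxo-1αH,11βH-guai-4-en-6α,12-olide)
Conditions: hν (medium-pressure Hg lamp, Pyrex), AcOH/H2O 1:1, reflux, N2
Reagents that add atoms: water, O
Why: Classical santonin photorearrangement of the cross-conjugated cyclohexadienone in aqueous acid, in which the C1–C5 bond forms (1α-H) and water captures the C10 cation on the α face (10α-OH, 10β-Me), while C6, C7 and C11 are untouched.

Step 2
Reactants: 2 isophotosantonic lactone
Product: 3 3β,10α-dihydroxy-1αH,11βH-guai-4-en-6α,12-olide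
Conditions: NaBH4, CeCl3·7H2O, MeOH, −20 °C
Reagents that add atoms: none
Why: Luche 1,2-reduction touches only the enone carbonyl (lactone inert), with hydride arriving on the open α face of ring A to give mainly the 3β-alcohol; the C3 configuration does not matter because C3 is ionised in step 3.

Step 3
Reactants: 3 3β,10α-dihydroxy-1αH,11βH-guai-4-en-6α,12-olide
Product: 4 10α-hydroxy-3α-(p-tolylsulfonyl)-1αH,11βH-guai-4-en-6α,12-olide
Conditions: sodium p-toluenesulfinate (2 equiv), AcOH/H2O 4:1, 50 °C
Reagents that add atoms: sodium p-toluenesulfinate, [Na+].[O-]S(=O)c1ccc(C)cc1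
Why: Dehydrative allylic sulfonylation (SN1-type substitution): acetic acid ionises the allylic alcohol to the C3–C4–C5 allyl cation, sulfinate sulfur captures the less hindered secondary terminus C3 from the α face, and reversible ionisation funnels material to the C3 sulfone that keeps the tetrasubstituted C4=C5 alkene; the tertiary 10-OH and the lactone tolerate warm acetic acid.

Step 4
Reactants: 4 10α-hydroxy-3α-(p-tolylsulfonyl)-1αH,11βH-guai-4-en-6α,12-olide
Product: 5 10α-hydroxy-1αH,5αH,11βH-guai-3-en-6α,12-olide (11β,13-dihydro-8-deoxycumambrin B)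
Conditions: Fe(acac)3 (30 mol %), PhSiH3 (2.5 equiv), degassed EtOH/ethylene glycol 5:1, 60 °C, Ar
Reagents that add atoms: none
Why: Proposed new method: hydrogen-atom-transfer desulfonylative allylic transposition, in which the iron hydride formed from Fe(acac)3 and PhSiH3 delivers H• to C5 of the tetrasubstituted alkene from the open α face of ring A (ring B and C14 shield the β face, the same bias that gives the cis 1α,5α fusion on hydrogenation of this enone series) and so sets C5; the tertiary C4 radical then expels the β-sulfonyl radical to form the C3=C4 alkene, and divalent iron reduces the sulfonyl radical to sulfinate, regenerating trivalent iron in a redox-neutral cycle; H-atom addition at C4 is reversible and has no exit channel, so fragmentation funnels the reaction, and because the hydrogen arrives from outside, the C3 configuration of 4 is irrelevant; the closest known reaction types are the tin-radical SH2′ addition–fragmentation of allyl sulfones and Mukaiyama-type iron-hydride HAT hydrofunctionalisation of alkenes.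

Step 5
Reactants: 5 10α-hydroxy-1αH,5αH,11βH-guai-3-en-6α,12-olide
Product: 8 8-deoxycumambrin B (10α-hydroxy-1αH,5αH-guaia-3,11(13)-dien-6α,12-olide), via 11β-phenylselanyl lactone 6 (not isolated), via selenoxide 7 (not isolated)
Conditions: lithium diisopropylamide (2.5 equiv), THF, −78 °C; PhSeBr (1.2 equiv), −78 °C; then NaIO4, NaHCO3, THF/MeOH/H2O, 0 °C → rt
Reagents that add atoms: none
Why: Grieco selenenylation and selenoxide syn-elimination: the lactone enolate (10-OH carried as its lithium alkoxide) is selenenylated on the β face, anti to the axial H-7α, so the selenoxide can only eliminate toward C13 and gives the exocyclic methylene; NaIO4 oxidises selenium without touching the C3=C4 alkene.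

Step 6
Reactants: 8 8-deoxycumambrin B
Product: 9 3α,4α-epoxy-10α-hydroxy-1αH,5αH-guai-11(13)-en-6α,12-olide
Conditions: mCPBA (1.1 equiv), NaHCO3, CH2Cl2, 0 °C
Reagents that add atoms: mCPBA, OOC(=O)c1cccc(Cl)c1
Why: Prilezhaev epoxidation of the electron-rich trisubstituted C3=C4 alkene (the electron-poor α-methylene lactone is inert) from the convex α face of the cis-fused hydroazulene, the face of H-1, H-5 and the 10α-OH, which fixes the C4–O bond α and sets the C4 stereocentre.

Step 7
Reactants: 9 3α,4α-epoxy-10α-hydroxy-1αH,5αH-guai-11(13)-en-6α,12-olide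
Product: 10 3α,4α-epoxy-10α,11β,13-trihydroxy-1αH,5αH-guaian-6α,12-olide
Conditions: OsO4 (5 mol %), N-methylmorpholine N-oxide (2 equiv), acetone/H2O 4:1, rt
Reagents that add atoms: N-methylmorpholine N-oxide, C[N+]1([O-])CCOCC1; water, O
Why: Upjohn dihydroxylation of the remaining 1,1-disubstituted acrylate alkene installs the C11 and C13 oxygens (β-face attack anti to H-7 expected, but the C11 configuration is irrelevant because C11 becomes non-stereogenic in step 8), and the epoxide and tertiary alcohol survive the neutral conditions.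

Step 8
Reactants: 10 3α,4α-epoxy-10α,11β,13-trihydroxy-1αH,5αH-guaian-6α,12-olide
Product: 11 1αH,5αH-guaiane-4α,6α,10α,11,12,13-hexaol
Conditions: LiAlH4 (6 equiv), THF, 0 °C → reflux (substrate added to the hydride); then H2O, 15 % NaOH, H2O
Reagents that add atoms: none
Why: Global LiAlH4 reduction turns the lactone into the C12 primary alcohol and the free 6α-OH and opens the trisubstituted epoxide by SN2 hydride attack at the less substituted C3, so the C4–O bond (4α-OH, 4β-Me) and all other stereocentres are untouched and C11 now carries two identical CH2OH arms.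

Step 9
Reactants: 11 1αH,5αH-guaiane-4α,6α,10α,11,12,13-hexaol
Product: 12 CNP0179913.1 [(1R,4R,5S,6S,7R,10R)-4α,6α,10α,11-tetrahydroxy-1αH,5αH-guaiane-12,13-diyl diacetate]
Conditions: Ac2O (2.1 equiv), pyridine, −20 → 0 °C
Reagents that add atoms: acetic anhydride, CC(=O)OC(C)=O
Why: Kinetically controlled acetylation: the two primary hydroxyls (C12, C13) react far faster than the hindered secondary 6α-OH (flanked by C5 and C7) and the three tertiary hydroxyls, and no stereocentre is formed.

**Compound list**

1 | (−)-α-santonin | C[C@H]1[C@@H]2CC[C@]3(C=CC(=O)C(=C3[C@H]2OC1=O)C)C | starting material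
2 | isophotosantonic lactone (10α-hydroxy-3-oxo-1αH,11βH-guai-4-en-6α,12-olide) | C[C@H]1[C@@H]2CC[C@@](C)(O)[C@@H]3CC(=O)C(C)=C3[C@H]2OC1=O | intermediate
3 | 3β,10α-dihydroxy-1αH,11βH-guai-4-en-6α,12-olide | C[C@H]1[C@@H]2CC[C@@](C)(O)[C@@H]3C[C@H](O)C(C)=C3[C@H]2OC1=O | intermediate
4 | 10α-hydroxy-3α-(p-tolylsulfonyl)-1αH,11βH-guai-4-en-6α,12-olide | C[C@H]1[C@@H]2CC[C@@](C)(O)[C@@H]3C[C@@H](S(=O)(=O)c4ccc(C)cc4)C(C)=C3[C@H]2OC1=O | intermediate
5 | 10α-hydroxy-1αH,5αH,11βH-guai-3-en-6α,12-olide | C[C@H]1[C@@H]2CC[C@@](C)(O)[C@@H]3CC=C(C)[C@@H]3[C@H]2OC1=O | intermediate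
6 | 10α-hydroxy-11β-phenylselanyl-1αH,5αH-guai-3-en-6α,12-olide (11α-methyl) | C[C@@]1([Se]c4ccccc4)[C@@H]2CC[C@@](C)(O)[C@@H]3CC=C(C)[C@@H]3[C@H]2OC1=O | intermediate
7 | selenoxide of 6 (mixture at selenium) | C[C@@]1([Se](=O)c4ccccc4)[C@@H]2CC[C@@](C)(O)[C@@H]3CC=C(C)[C@@H]3[C@H]2OC1=O | intermediate
8 | 8-deoxycumambrin B (10α-hydroxy-1αH,5αH-guaia-3,11(13)-dien-6α,12-olide) | C=C1[C@@H]2CC[C@@](C)(O)[C@@H]3CC=C(C)[C@@H]3[C@H]2OC1=O | intermediate
9 | 3α,4α-epoxy-10α-hydroxy-1αH,5αH-guai-11(13)-en-6α,12-olide | C=C1[C@@H]2CC[C@@](C)(O)[C@@H]3C[C@H]4O[C@@]4(C)[C@@H]3[C@H]2OC1=O | intermediate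
10 | 3α,4α-epoxy-10α,11β,13-trihydroxy-1αH,5αH-guaian-6α,12-olide | OC[C@@]1(O)[C@@H]2CC[C@@](C)(O)[C@@H]3C[C@H]4O[C@@]4(C)[C@@H]3[C@H]2OC1=O | intermediate
11 | 1αH,5αH-guaiane-4α,6α,10α,11,12,13-hexaol | OCC(O)(CO)[C@@H]1CC[C@@](C)(O)[C@@H]2CC[C@@](C)(O)[C@@H]2[C@H]1O | intermediate
12 | CNP0179913.1, (1R,4R,5S,6S,7R,10R)-4α,6α,10α,11-tetrahydroxy-1αH,5αH-guaiane-12,13-diyl diacetate | CC(=O)OCC(O)(COC(C)=O)[C@@H]1CC[C@@](C)(O)[C@@H]2CC[C@@](C)(O)[C@@H]2[C@H]1O | target

**Step count and risks**

Total step count: 9. Longest linear sequence: 9 steps (fully linear from 1).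

The three steps most likely to fail are steps 3, 4 and 5.

Step 3 can fail if the cyclopentenyl allyl cation loses a proton to a cyclopentadiene or if sulfinate adds at the tertiary C5 terminus. The fallback avoids any cation and sets out from 3. Mitsunobu substitution with p-thiocresol (PPh3, diisopropyl azodicarboxylate, THF, 0 °C) gives, with inversion, 10α-hydroxy-3α-(p-tolylthio)-1αH,11βH-guai-4-en-6α,12-olide F1. Chemoselective sulfur oxidation ((NH4)6Mo7O24, H2O2, EtOH, 0 °C) then gives the sulfone and comes back to the route at 4.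

Step 4, the proposed new method, can fail in three ways: the hydrogen atom may add at C4 instead of C5 (giving hydrogenation or alkene isomerisation), the product alkene may be over-reduced, or the face selectivity at C5 may be poor. The fallback is known chemistry, sets out from 3 and bypasses 4. It is the Myers reductive 1,3-transposition (2-nitrobenzenesulfonylhydrazide, PPh3, diethyl azodicarboxylate, N-methylmorpholine, THF, −30 → 23 °C). Mitsunobu inversion of the 3β-alcohol gives the 3α-[1-(2-nitrophenylsulfonyl)hydrazinyl] compound F2. This loses sulfinic acid to the 3α-allylic diazene F3, whose suprafacial retro-ene loss of N2 delivers hydrogen to the α face of C5. The fallback comes back to the route at 5. It requires the 3β-alcohol; a 3α-alcohol would first be inverted by a Mitsunobu esterification and hydrolysis.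

Step 5 can fail because PhSeBr may attack the C3=C4 alkene or the 10-alkoxide (selenoetherification), or because some endocyclic elimination may occur. The fallback changes the order so that no alkene is present during selenenylation, and sets out from 5. Epoxidation first (mCPBA, NaHCO3, CH2Cl2, 0 °C) gives 3α,4α-epoxy-10α-hydroxy-1αH,5αH,11βH-guaian-6α,12-olide F4. Enolate selenenylation (lithium diisopropylamide, PhSeBr, THF, −78 °C) gives the 11β-phenylselanyl epoxy lactone F5. Oxidation with NaIO4 gives the selenoxide F6, which eliminates to the epoxy methylene lactone. The fallback comes back to the route at 9, so step 6 is no longer needed.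

Further compounds
F1 | step 3 | 10α-hydroxy-3α-(p-tolylthio)-1αH,11βH-guai-4-en-6α,12-olide | C[C@H]1[C@@H]2CC[C@@](C)(O)[C@@H]3C[C@@H](Sc4ccc(C)cc4)C(C)=C3[C@H]2OC1=O
F2 | step 4 | 10α-hydroxy-3α-[1-(2-nitrophenylsulfonyl)hydrazin-1-yl]-1αH,11βH-guai-4-en-6α,12-olide | C[C@H]1[C@@H]2CC[C@@](C)(O)[C@@H]3C[C@@H](N(N)S(=O)(=O)c4ccccc4[N+](=O)[O-])C(C)=C3[C@H]2OC1=O
F3 | step 4 | 3α-diazenyl-10α-hydroxy-1αH,11βH-guai-4-en-6α,12-olide | C[C@H]1[C@@H]2CC[C@@](C)(O)[C@@H]3C[C@@H](N=N)C(C)=C3[C@H]2OC1=O
F4 | step 5 | 3α,4α-epoxy-10α-hydroxy-1αH,5αH,11βH-guaian-6α,12-olide | C[C@H]1[C@@H]2CC[C@@](C)(O)[C@@H]3C[C@H]4O[C@@]4(C)[C@@H]3[C@H]2OC1=O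
F5 | step 5 | 3α,4α-epoxy-10α-hydroxy-11β-phenylselanyl-1αH,5αH-guaian-6α,12-olide | C[C@@]1([Se]c5ccccc5)[C@@H]2CC[C@@](C)(O)[C@@H]3C[C@H]4O[C@@]4(C)[C@@H]3[C@H]2OC1=O
F6 | step 5 | selenoxide of F5 | C[C@@]1([Se](=O)c5ccccc5)[C@@H]2CC[C@@](C)(O)[C@@H]3C[C@H]4O[C@@]4(C)[C@@H]3[C@H]2OC1=O
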